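Slowness is what to watch in these flasks: a starting complex waits for its partner, and that wait can be reckoned.

    complex with one exchanged + incoming ligand → leaving ligand + complex with two exchanged (k1 = 10.3 L mol⁻¹ s⁻¹)
    crystals ⇌ leaving ligand, rate k2*(cs2 - [leaving ligand]) while solid is left; crystals form when [leaving ligand] > cs2 (cs2 = 0.88 mM, k2 = 3.42 s⁻¹)
    starting complex + incoming ligand → leaving ligand + complex with one exchanged (k3 = 10.3 L mol⁻¹ s⁻¹)
    starting complex + complex with two exchanged → side product (k4 = 12.0 L mol⁻¹ s⁻¹)

common to all: time 50 s

| run | starting complex | incoming ligand | remark |
|---|---|---|---|
| eta | 0.010 M (fed, over 30 s) | 1.00 equiv | all else is in the flask from the start; the feed brings no volume worth counting |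
| epsilon | 0.010 M | 1.00 equiv (fed, over 30 s) | all else is in the flask from the start; the feed brings no volume worth counting |
| beta | 0.010 M | 1.00 equiv | everything together at the start |

- percent here means starting complex units held: one side product counts as two
- what is said of leaving ligand includes crystals
- crystals is a solid; its amount is given per volume of the solution
- run time (eta): 50 s

- the flask with the highest amount of side product, in percent of the starting complex charged ("all alike" if they lie within 1.5 percentage points) (eta / epsilon / beta / all alike)
- final side product, as a percentage of the starting complex charged, in eta
- final side product, as a percentage of the starting complex charged, in epsilon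
- final side product, as a percentage of the starting complex charged, in beta

A starting complex has two possible partners, incoming ligand and complex with two exchanged, and each loss of a starting complex takes one partner away. Incoming ligand spent on complex with one exchanged merely becomes complex with two exchanged, which is still a partner. So starting complex minus partners stays constant once the charge is in, and at 1.00 equiv that difference is zero. I carry the meeting time τ, the lifetime of a starting complex against the full charge of partner, 9.71 s, and beta runs for N = 5.15 such times.

I reckon the fraction of starting complex left in beta in powers of ten, by two ways. If the partner stayed at its charge (the pseudo-first-order picture), the fraction would be e to the minus N, a fall of 2.24 powers of ten, or 0.580 %. If the partner falls with the starting complex and every loss runs at 10.3 L mol⁻¹ s⁻¹, the fraction is one over one plus N, a fall of 0.789 powers of ten, or 16.3 %. They part by a factor of 28.1, and the first way cheats: it keeps at full charge a partner that the pair count has shrinking. With the side step's 12.0 L mol⁻¹ s⁻¹ in place of 10.3 L mol⁻¹ s⁻¹, the second way gives 14.3 %, so I commit to that span.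

My reckoning gives no side product figure. In eta and epsilon the fed reactant arrives on average half way through the feed, so its time in the flask is on average shorter than in beta, and I bet on beta for the most side product. The count does not part eta from epsilon.

The forecast says beta, with 36.5 % in eta, 30.5 % in epsilon and 39 % in beta, putting “the all-at-once flask highest because both partners coexist longest”.

The simulation gives 37.2 % in eta, 30.8 % in epsilon and 40.2 % in beta, so beta holds the most.

Beta's run is longer than its meeting time, and at 50.0 s beta holds 15 % of its starting complex, beside 3.26 % of the incoming ligand's charge and 12.0 % complex with two exchanged. In eta, counting from the middle of the feed leaves 3.61 meeting times, one over one plus that is 21.7 %, and at 50.0 s eta holds 22 % of its starting complex, with side product at 37.2 %.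

The constants were drawn at random within sensible limits.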